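Which species holds most of the charge in the flask at 40 min, and how much of it? Anyone repeating the run should watch intermediate B against the substrate lost.

| setting | epsilon | alpha | delta | flask |
|---|---|---|---|---|
| substrate | 0.13 M (fed, over 10 min) | 0.30 M (fed, over 10 min) | 0.20 M (fed, over 10 min) | 0.20 M (fed, over 10 min) |
| reagent | 0.22 M | 0.22 M | 0.44 M | 0.220 M |
| remark | run made earlier | run made earlier | run made earlier |  |
| time |  |  |  | 40 min |

| run | time / min | intermediate A / % | product / % | intermediate D / % | intermediate B / % | intermediate C / % | substrate / % |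
|---|---|---|---|---|---|---|---|
| epsilon | 3.00 | 0 | 0 | 0.4 | 1.1 | 0.2 | 28.3 |
| epsilon | 8.00 | 2.3 | 0.3 | 2.1 | 7.5 | 0.7 | 67.4 |
| epsilon | 15.0 | 4.4 | 1.0 | 6.9 | 20.0 | 2.5 | 63.9 |
| epsilon | 25.0 | 7.0 | 6.7 | 11.1 | 32.0 | 3.8 | 41.2 |
| epsilon | 30.0 | 6.8 | 7.6 | 12.3 | 37.4 | 4.1 | 33.5 |
| alpha | 3.00 | 0 | 0.4 | 0.2 | 1.0 | 0 | 28.2 |
| alpha | 8.00 | 2.1 | 0.9 | 1.9 | 7.6 | 1.3 | 67.3 |
| alpha | 15.0 | 4.1 | 1.3 | 7.7 | 20.4 | 2.4 | 65.4 |
| alpha | 25.0 | 6.3 | 6.0 | 11.4 | 32.4 | 5.4 | 41.7 |
| alpha | 30.0 | 6.7 | 7.5 | 12.5 | 36.9 | 4.3 | 31.7 |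
| delta | 6.00 | 0.3 | 0.2 | 2.0 | 4.3 | 0 | 52.2 |
| delta | 12.0 | 3.5 | 1.3 | 4.7 | 14.6 | 2.6 | 73.5 |
| delta | 20.0 | 4.2 | 4.7 | 8.8 | 26.9 | 2.7 | 50.9 |
| delta | 25.0 | 4.2 | 7.7 | 10.3 | 33.1 | 3.1 | 41.2 |
| delta | 30.0 | 3.5 | 11.0 | 12.1 | 36.5 | 2.6 | 33.4 |

(scatter of a reading: 0.5 percentage points)

- percentages count the whole charge, also what has not yet gone in

- the species in which most of what was charged as substrate, at 40 min sits (intermediate D / intermediate B / substrate / intermediate A / product / intermediate C)
- the largest share itself, whichever of these holds it, in percent of the substrate charged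

I followed one molecule of substrate and asked its chances at the fork. At 30.0 min, on the mean of the earlier runs, the fork share, meaning intermediate B as a fraction of the substrate lost (a selectivity), was 0.550. The epsilon run already gave 0.554 at 15.0 min, so I kept the share fixed in time.

After the feed, the substrate readings fell with a mean rate constant of 0.0451 min⁻¹. Reagent at 0.44 M in the delta run against 0.22 M in the epsilon run, with the substrate charges differing too, left substrate at 33.4% against 33.5%, so I let the loss of substrate slow the rate.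

Flask, loss rate at the end of the feed: 0.0363 min⁻¹ of the charge

Slowing factor up to 40 min: 0.259

Loss rate then: 0.00939 min⁻¹, so fraction left 0.208

Intermediate B: 43.6%

That is more than the substrate left and, taken singly, more than the remaining loss of 35.6%, so I committed to intermediate B.

The forecast named intermediate B at 43%, holding substrate loss “first order and independent of reagent”.

The flask gives intermediate B at 43.0%.

    substrate → intermediate A (k = 0.0120 min⁻¹)
    substrate → intermediate B (k = 0.0330 min⁻¹)
    intermediate A ⇌ intermediate C (K = 0.790, k = 0.590 min⁻¹)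
    intermediate B ⇌ intermediate D (K = 0.350, k = 0.870 min⁻¹)
    reagent + intermediate C → product (k = 0.470 L mol⁻¹ min⁻¹)

With substrate at 20.9%, the flask's own fork share comes to 0.544 against the 0.550 I carried. The same flask read at 1.0 h takes the same reckoning with a longer slowing: the factor becomes 0.105, the fraction left 0.0846, and intermediate B 50.3%. That flask gives substrate at 8.49% and intermediate B at 49.7%.

Readings and results come from a simulation with made-up constants, noise included.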